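## Structural features

The target is a 6,7-dihydro-5H-cyclopenta[c]pyridine: pyridine ring A (C1, N2, C3, C4) is fused through C4a–C7a to cyclopentanone ring B (C5, C6, C7). C3 carries a (1E,3E,5S)-3,5-dimethylhepta-1,3-dienyl chain whose single stereocentre is remote from the core, so the chain can be made separately and attached late. Ring B holds two adjacent, fully substituted stereocentres, C5 (R; OH, CO2Me) and C6 (S; CH3, OAc), with the two oxygens trans, next to the C7 ketone that is conjugated with ring A. The fragile points are these: the tertiary C5 hydroxyl is β to the C7 ketone, so base can open ring B by retro-aldol cleavage of C5–C6 and erase both stereocentres; the tertiary α-acetoxy ketone is an activated ester; the dienyl pyridine does not tolerate strong acid, oxidants or hard nucleophiles; and the allylic sec-butyl centre must not be epimerised. The real difficulty is the vicinal pair of quaternary carbinol carbons in absolute and relative configuration, together with the need to tell two tertiary hydroxyls apart. The key step uses the fact that, once ring B is opened at C7–C7a, C5 and C6 are the two carbons of an open-chain tetrasubstituted alkene. If C7 and the ester carbon on C5 are cis on that alkene, delivery of both oxygens to one face gives the trans C5–O/C6–O array after C7 is tied back to C7a. Because the oxygens end up trans on a five-membered ring, a cyclic diol protecting group cannot be carried through the ring closure, and acetyl migration from O6 to O5 is not a concern in the bicycle.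

## Logic of the disconnections

25 ⇒ 24: the O5–Si bond is cut. The free C5 hydroxyl is the base-labile element, so it is unveiled last. The gain is that every earlier step runs on a compound with no retro-aldol pathway. The demand is a non-basic desilylation that spares the acetate, the ester and the diene.

24 ⇒ 19 + 23: the C3–C1′ bond is cut. It is an sp2–sp2 bond at a pyridine carbon next to nitrogen and para to the acyl group, hence an activated C–Cl for cross-coupling. The gain is convergence, with the whole chain arriving in one piece. The demand is a mild base, retention of both alkene geometries, and a chloride that has survived all earlier steps.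

23 ⇒ 22 ⇒ 20: C1′=C2′ is cut first, then C3′=C4′. Both are carbonyl olefinations that lead back to a chiral-pool alcohol. The gain is that the only chain stereocentre is bought. The demand is E control twice and no epimerisation of the α-branched aldehyde 21.

19 ⇒ 17 (through 18): the O6–acyl bond is cut. An acetate present before ring closure would compete as an electrophile, so acetyl is introduced only afterwards. The demand is that O6 carries a group much more labile than the one on O5.

17 ⇒ 15 (through 16): the C7–C7a bond is cut. C7a is an aryl anion equivalent (C–Br), and C7 is the ester carbon on C6. Ring size decides between the two esters (five-membered against four-membered). The gain is that ring B disappears and the stereocentres sit in an open chain. The demand is metalation in the presence of two esters and two silyl ethers, and two separate (not cyclic) protecting groups.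

15 ⇒ 14 ⇒ 13: the two O–Si bonds are cut. The hydroxyls are told apart in the open chain, where the bromopyridyl group shields the oxygen on C2. The demand is a site-selective first silylation.

13 ⇒ 12: both C–O bonds are cut (C2–O and C3–O, the later C5–O and C6–O). Both stereocentres vanish and an achiral, flat precursor remains. The demand is enantioface-selective syn delivery of two oxygens to a tetrasubstituted acceptor alkene, and a geometrically pure Z alkene.

12 ⇒ 10 (through 11) ⇒ 8 (through 9): the two ester C–O bonds are cut and re-formed through a cyclic anhydride. The ring can only hold the carboxyl carbons cis, so a mixture of isomers is converted into one geometry. The demand is that the E acid isomerises under the ring-closing conditions.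

8 ⇒ 4 + 5 (through 6 and 7): the C=C bond is cut by an aldol addition and elimination sequence. The gain is two simple esters. No demand is put on geometry.

4 ⇒ 3 ⇒ 1 + 2: the aryl–C bond (later C4a–C5) is cut by SNAr, after one ester carbon is removed. The demand is substitution at C4 and not at C2 of the pyridine.

## Other disconnections considered

Alternative 1: C4a–C7a, C3–C4 and N2–C1 are cut together. This leaves the silyl-capped 1,6-diyne A2 (ynone, C6 acetate, C5 carbinol with ethynyl and ester) and the dienyl nitrile A3. In the forward sense CpCo(CO)2 (heat or light) would form a cobaltacyclopentadiene from the two alkynes and insert the nitrile, giving the 1-silyl pyridine A1, from which silicon must still be removed.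
- In favour: two rings and three skeletal bonds are made in one step, the chain arrives with the nitrile, and the silyl group should steer the nitrile carbon to C3. In bond-forming power this is better than the chosen key step.
- Against: A2 already contains both quaternary stereocentres, now flanked by an ynone and a propargylic carbinol that is itself β to a ketone. The stereochemical problem is therefore not solved, only moved to a more sensitive substrate. Cobalt may also bind the diene of A3 or engage its conjugated C=C.
- Comparison: the reaction class is established, which the chosen key step is not, so on precedent it is better. After the key step it is clearly shorter (one protodesilylation against eight steps). Before the key step it is longer and without a clear source of asymmetry, so overall it is judged weaker.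

Alternative 2: C6–C7 is cut, leading to the keto aldehyde A5 (formyl group on the pyridine, methyl ketone on the silyloxy-bearing C5). In the forward sense a chiral triazolium-derived carbene would turn the aldehyde into a Breslow intermediate that adds to the ketone, closing ring B to A4.
- In favour: intramolecular aldehyde–ketone benzoin closures to five-membered tertiary ketols are well established, and no metal is needed. A4 is the same compound as 18, so the end game would be identical; on these points it is equal or better.
- Against: only C6 is created. C5 must already be present as one enantiomer in A5, an α-silyloxy β-keto ester without α-hydrogen that is prone to retro-Claisen deacylation by the carbene or its base. The trans O/O relationship then depends on a match between catalyst and the existing centre. The formyl group must also be installed next to a quaternary benzylic carbon.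
- Comparison: the mechanism (umpolung) is better precedented than the chosen iron chemistry. Structurally it gives a ring and one centre where the chosen step gives two centres and no ring, so a second asymmetric operation is needed. Step economy is equal after the key step and probably worse before it.

Alternative 3: C4a–C5 is cut, leading to the pyridyl boronate A7, whose side chain is an α-keto ester joined through the acetoxy-bearing C6 to the aryl ketone. In the forward sense [Rh(cod)OH]2 with a chiral diene or bisphosphine would transmetalate to an aryl–rhodium species (monovalent rhodium) that adds 5-exo to the keto ester carbonyl, giving A6.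
- In favour: A6 has the free C5 hydroxyl and the C6 acetate already in place, so no protecting groups are needed and only the cross-coupling remains. In end-game length it is better than the chosen plan. Aryl–rhodium additions to α-keto esters are well known and tolerant.
- Against: A7 is a 2-acyloxy-1,3-dicarbonyl compound fused to an α-keto ester. It is prone to hydration and retro-Claisen cleavage under the aqueous base needed for transmetalation, and its quaternary C6 centre must be made enantioselectively beforehand. An acyl-flanked pyridyl boronate is liable to protodeboronation, and the last coupling would run on the free β-hydroxy ketone.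
- Comparison: mechanistically it is equal or better in precedent. Structurally it sets one centre with the ring, where the chosen step sets two. It is shorter after the key step, but longer and more fragile before it.

Key step: step 6

Remark on stereochemistry: syn delivery of two oxygens to the Z diester 12 gives the (2R,3S) diol 13. C2 and C3 of 13 become C5 (R) and C6 (S) of the bicycle with the oxygens trans, so the structures agree with one another and none is revised.

Remark on design: 12 keeps both halogens. Chlorine and bromine make the pyridine nitrogen non-basic towards iron and peroxide, and bromine later fixes the site of ring closure. 12 is made through the cyclic anhydride and kept from light, because any E isomer would lead to the wrong (cis O/O) diastereomer.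

Remark on the ligand: its enantiomer is chosen so that the (2R,3S) diol is formed.

Numbering: open-chain compounds use butanedioate numbering (C2 = later C5, C3 = later C6); bicyclic compounds use cyclopenta[c]pyridine numbering.

## Route

Step 1
Reactants: 1 5-bromo-2,4-dichloropyridine; 2 dimethyl malonate
Product: 3 dimethyl 2-(5-bromo-2-chloropyridin-4-yl)propanedioate
Conditions: Cs2CO3, DMSO, 60 °C
Reagents that add atoms: none
Why: SNAr; the malonate anion attacks C4, which is para to nitrogen, further activated by the ortho bromine, and the usual site for carbon nucleophiles in 2,4-dichloropyridines. The product is held as its unreactive enolate, which prevents a second substitution.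

Step 2
Reactants: 3 dimethyl 2-(5-bromo-2-chloropyridin-4-yl)propanedioate
Product: 4 methyl 2-(5-bromo-2-chloropyridin-4-yl)acetate
Conditions: LiCl, H2O, DMSO, 120 °C
Reagents that add atoms: none
Why: Krapcho dealkoxycarbonylation; chloride demethylates one ester and the carboxylate loses CO2 through a pyridyl-stabilised carbanion. The near-neutral conditions leave both ring halogens in place.

Step 3
Reactants: 4 methyl 2-(5-bromo-2-chloropyridin-4-yl)acetate; 5 methyl pyruvate
Product: 8 dimethyl 2-(5-bromo-2-chloropyridin-4-yl)-3-methylbut-2-enedioate (E/Z mixture), via lithium aldolate 6 (not isolated), via aldol acetate 7 (not isolated)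
Conditions: LiN(SiMe3)2, THF, −78 °C; 5; Ac2O, −78 → 0 °C; DBU, rt
Reagents that add atoms: none
Why: Aldol addition of the ester enolate to the ketone carbonyl of 5, O-acetylation of the tertiary alkoxide, and E1cB elimination through the pyridyl- and ester-stabilised carbanion. Alkene geometry is not controlled and need not be, because step 4 converts both isomers into one ring.

Step 4
Reactants: 8 dimethyl 2-(5-bromo-2-chloropyridin-4-yl)-3-methylbut-2-enedioate (E/Z mixture)
Product: 10 3-(5-bromo-2-chloropyridin-4-yl)-4-methylfuran-2,5-dione, via diacid 9 (not isolated)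
Conditions: LiOH, THF/H2O, 40 °C; aq. HCl; then Ac2O, NaOAc (cat.), 100 °C
Reagents that add atoms: lithium hydroxide, [Li+].[OH-]
Why: Saponification and dehydrative closure; the Z acid closes directly and the E acid isomerises under the hot acetate conditions (mixed anhydride, reversible γ-deprotonation) into the five-membered anhydride. The ring can only hold the two carboxyl carbons cis, which fixes the geometry.

Step 5
Reactants: 10 3-(5-bromo-2-chloropyridin-4-yl)-4-methylfuran-2,5-dione
Product: 12 dimethyl (Z)-2-(5-bromo-2-chloropyridin-4-yl)-3-methylbut-2-enedioate, via half-ester 11 (not isolated)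
Conditions: MeOH, Et3N, rt; then MeI, K2CO3, DMF, rt, dark
Reagents that add atoms: methanol, CO; iodomethane, CI
Why: Methanolysis of the anhydride (expected at the less hindered carbonyl next to the methyl-bearing carbon) and SN2 methylation of the carboxylate. No bond to an alkene carbon is touched, so the Z geometry is kept; light is excluded to avoid photoisomerisation.

Step 6
Reactants: 12 dimethyl (Z)-2-(5-bromo-2-chloropyridin-4-yl)-3-methylbut-2-enedioate
Product: 13 dimethyl (2R,3S)-2-(5-bromo-2-chloropyridin-4-yl)-2,3-dihydroxy-3-methylbutanedioate
Conditions: Fe(OTf)2 (10 mol%), trans-N,N′-dimethyl-N,N′-bis(2-methylquinolin-8-yl)cyclohexane-1,2-diamine (10 mol%, of the enantiomeric series that gives the (2R,3S) diol), 30% aq. H2O2 (slow addition), MeOH, −20 °C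
Reagents that add atoms: hydrogen peroxide, OO
Why: Proposed new method: H2O2 oxidises the divalent iron complex, through an iron hydroperoxide, to a high-valent iron oxo-hydroxo unit whose two cis oxygen ligands add across C2=C3 of 12 in a concerted (3+2) manner, so both C–O bonds form on the same face and no ring is closed. The closest known reaction type is the enantioselective cis-dihydroxylation of electron-poor trisubstituted alkenes with chiral tetradentate N4 iron catalysts and H2O2 (more remotely the osmium tetroxide asymmetric dihydroxylation); a tetrasubstituted diester of this kind has not been shown, hence the label. The relative configuration of C2 and C3 is fixed by the substrate, since suprafacial delivery to the Z alkene can only give one diastereomer. The absolute configuration (2R,3S) is fixed by the ligand, whose chiral pocket has to tell the alkene end carrying the bulky, twisted bromopyridyl group from the end carrying methyl. The step needs enantioface selectivity, diol-over-epoxide selectivity and chemoselectivity for the alkene over the pyridine nitrogen. The two cis-labile sites of the complex favour the diol, the chloro and bromo substituents make the nitrogen too weakly basic to bind iron or be N-oxidised, and an acceptor alkene suits this class of oxidant, which, unlike OsO4, accepts electron-poor alkenes.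

Step 7
Reactants: 13 dimethyl (2R,3S)-2-(5-bromo-2-chloropyridin-4-yl)-2,3-dihydroxy-3-methylbutanedioate
Product: 14 dimethyl (2R,3S)-2-(5-bromo-2-chloropyridin-4-yl)-2-hydroxy-3-methyl-3-[(trimethylsilyl)oxy]butanedioate
Conditions: TMSCl (1.1 equiv), imidazole, CH2Cl2, −20 → 0 °C
Reagents that add atoms: chlorotrimethylsilane, C[Si](C)(C)Cl
Why: Site-selective silylation; the hydroxyl on C3 has a methyl neighbour, whereas the one on C2 is shielded by the ortho-bromopyridyl group and is less nucleophilic. Any bis-silylated material can be returned to 13 by mild methanolysis.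

Step 8
Reactants: 14 dimethyl (2R,3S)-2-(5-bromo-2-chloropyridin-4-yl)-2-hydroxy-3-methyl-3-[(trimethylsilyl)oxy]butanedioate
Product: 15 dimethyl (2R,3S)-2-(5-bromo-2-chloropyridin-4-yl)-3-methyl-2-[(triethylsilyl)oxy]-3-[(trimethylsilyl)oxy]butanedioate
Conditions: TESOTf, 2,6-lutidine, CH2Cl2, 0 °C → rt
Reagents that add atoms: triethylsilyl trifluoromethanesulfonate, CC[Si](CC)(CC)OS(=O)(=O)C(F)(F)F
Why: Silyl triflates silylate even hindered tertiary alcohols. Two open-chain ethers are used because a cyclic diol derivative would require a trans-fused bicycle at ring closure. The triethylsilyl ether outlasts the trimethylsilyl ether by a wide margin in acid methanolysis, which step 10 relies on.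

Step 9
Reactants: 15 dimethyl (2R,3S)-2-(5-bromo-2-chloropyridin-4-yl)-3-methyl-2-[(triethylsilyl)oxy]-3-[(trimethylsilyl)oxy]butanedioate
Product: 17 methyl (5R,6S)-3-chloro-6-methyl-7-oxo-5-[(triethylsilyl)oxy]-6-[(trimethylsilyl)oxy]-6,7-dihydro-5H-cyclopenta[c]pyridine-5-carboxylate, via arylmagnesium chloride 16 (not isolated)
Conditions: iPrMgCl·LiCl (1.1 equiv), THF, −40 → 0 °C; aq. NH4Cl
Reagents that add atoms: none
Why: Parham-type cyclisation; bromine–magnesium exchange at the electron-poor pyridine, then 5-exo-trig attack of the aryl carbon on the ester carbonyl attached to C3 and loss of methoxide (the other ester could only close a four-membered ring). The new ketone has no α-hydrogen and O5 is capped, so neither stereocentre can be lost; magnesium rather than lithium is chosen to suppress O-to-C silyl shifts.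

Step 10
Reactants: 17 methyl (5R,6S)-3-chloro-6-methyl-7-oxo-5-[(triethylsilyl)oxy]-6-[(trimethylsilyl)oxy]-6,7-dihydro-5H-cyclopenta[c]pyridine-5-carboxylate
Product: 19 methyl (5R,6S)-6-acetoxy-3-chloro-6-methyl-7-oxo-5-[(triethylsilyl)oxy]-6,7-dihydro-5H-cyclopenta[c]pyridine-5-carboxylate, via C6 alcohol 18 (not isolated)
Conditions: PPTS, MeOH, 0 °C; evaporate; then Ac2O, Et3N, DMAP, CH2Cl2, rt
Reagents that add atoms: acetic anhydride, CC(=O)OC(C)=O
Why: Acid methanolysis removes the trimethylsilyl group selectively, and DMAP-catalysed acylation then acetylates the tertiary α-ketol. O5 stays silylated, so only O6 can be acylated.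

Step 11
Reactants: 20 (S)-2-methylbutan-1-ol
Product: 22 (2E,4S)-2,4-dimethylhex-2-enal, via (S)-2-methylbutanal 21 (not isolated)
Conditions: TEMPO (cat.), KBr, NaOCl, NaHCO3, CH2Cl2/H2O, 0 °C; dried organic phase, then Ph3P=C(CH3)CHO, toluene, 80 °C
Reagents that add atoms: 2-(triphenylphosphoranylidene)propanal, CC(C=O)=P(c1ccccc1)(c1ccccc1)c1ccccc1
Why: Buffered nitroxyl/hypochlorite oxidation should give the α-branched aldehyde without epimerisation, and it is used in solution at once. Wittig olefination with the formyl-stabilised ylide gives the E trisubstituted enal under thermodynamic control.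

Step 12
Reactants: 22 (2E,4S)-2,4-dimethylhex-2-enal
Product: 23 2-[(1E,3E,5S)-3,5-dimethylhepta-1,3-dien-1-yl]-4,4,5,5-tetramethyl-1,3,2-dioxaborolane
Conditions: CH2(Bpin)2, lithium 2,2,6,6-tetramethylpiperidide, THF, 0 °C; then 22, −78 °C → rt
Reagents that add atoms: bis(pinacolato)borylmethane, CC1(C)OB(CB2OC(C)(C)C(C)(C)O2)OC1(C)C
Why: Boron-Wittig olefination; 1,2-addition of the α-boryl carbanion to the aldehyde and syn elimination of boron and oxygen should give the E alkenyl boronate. The stabilised carbanion is a poor base, so the γ-stereocentre of the enal is not deprotonated.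

Step 13
Reactants: 19 methyl (5R,6S)-6-acetoxy-3-chloro-6-methyl-7-oxo-5-[(triethylsilyl)oxy]-6,7-dihydro-5H-cyclopenta[c]pyridine-5-carboxylate; 23 2-[(1E,3E,5S)-3,5-dimethylhepta-1,3-dien-1-yl]-4,4,5,5-tetramethyl-1,3,2-dioxaborolane
Product: 24 methyl (5R,6S)-6-acetoxy-3-[(1E,3E,5S)-3,5-dimethylhepta-1,3-dien-1-yl]-6-methyl-7-oxo-5-[(triethylsilyl)oxy]-6,7-dihydro-5H-cyclopenta[c]pyridine-5-carboxylate
Conditions: Pd(OAc)2 (5 mol%), SPhos (10 mol%), K3PO4, THF/H2O (20:1), 40 °C
Reagents that add atoms: none
Why: Suzuki–Miyaura coupling; zerovalent palladium inserts readily into the C3–Cl bond, which is next to nitrogen and para to the acyl group, and transmetalation of the alkenyl boronate retains both alkene geometries. The silyl group on O5 blocks base-induced retro-aldol opening of ring B.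

Step 14
Reactants: 24 methyl (5R,6S)-6-acetoxy-3-[(1E,3E,5S)-3,5-dimethylhepta-1,3-dien-1-yl]-6-methyl-7-oxo-5-[(triethylsilyl)oxy]-6,7-dihydro-5H-cyclopenta[c]pyridine-5-carboxylate
Product: 25 methyl (5R,6S)-6-acetoxy-3-[(1E,3E,5S)-3,5-dimethylhepta-1,3-dien-1-yl]-5-hydroxy-6-methyl-7-oxo-6,7-dihydro-5H-cyclopenta[c]pyridine-5-carboxylate
Conditions: HF·pyridine, pyridine, THF, 0 °C → rt
Reagents that add atoms: none
Why: Fluoride-driven cleavage of the Si–O bond under buffered, non-basic conditions; the acetate, the methyl ester and the diene should be untouched and the β-hydroxy ketone is never exposed to base.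

## Compound list

1 | 5-bromo-2,4-dichloropyridine | Clc1cc(Cl)c(Br)cn1 | starting material
2 | dimethyl malonate | COC(=O)CC(=O)OC | starting material
3 | dimethyl 2-(5-bromo-2-chloropyridin-4-yl)propanedioate | COC(=O)C(C(=O)OC)c1cc(Cl)ncc1Br | intermediate
4 | methyl 2-(5-bromo-2-chloropyridin-4-yl)acetate | COC(=O)Cc1cc(Cl)ncc1Br | intermediate
5 | methyl pyruvate | CC(=O)C(=O)OC | starting material
6 | lithium aldolate of dimethyl 2-(5-bromo-2-chloropyridin-4-yl)-3-hydroxy-3-methylbutanedioate (diastereomer mixture, not isolated) | COC(=O)C(c1cc(Cl)ncc1Br)C(C)(O[Li])C(=O)OC | intermediate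
7 | dimethyl 2-acetoxy-3-(5-bromo-2-chloropyridin-4-yl)-2-methylbutanedioate (diastereomer mixture, not isolated) | COC(=O)C(c1cc(Cl)ncc1Br)C(C)(OC(C)=O)C(=O)OC | intermediate
8 | dimethyl 2-(5-bromo-2-chloropyridin-4-yl)-3-methylbut-2-enedioate (E/Z mixture) | COC(=O)C(c1cc(Cl)ncc1Br)=C(C)C(=O)OC | intermediate
9 | 2-(5-bromo-2-chloropyridin-4-yl)-3-methylbut-2-enedioic acid (E/Z mixture, not isolated) | OC(=O)C(c1cc(Cl)ncc1Br)=C(C)C(=O)O | intermediate
10 | 3-(5-bromo-2-chloropyridin-4-yl)-4-methylfuran-2,5-dione | CC1=C(c2cc(Cl)ncc2Br)C(=O)OC1=O | intermediate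
11 | (Z)-2-(5-bromo-2-chloropyridin-4-yl)-4-methoxy-3-methyl-4-oxobut-2-enoic acid (triethylammonium salt in the flask, not isolated) | COC(=O)/C(C)=C(/c1cc(Cl)ncc1Br)C(=O)O | intermediate
12 | dimethyl (Z)-2-(5-bromo-2-chloropyridin-4-yl)-3-methylbut-2-enedioate | COC(=O)/C(c1cc(Cl)ncc1Br)=C(/C)C(=O)OC | intermediate
13 | dimethyl (2R,3S)-2-(5-bromo-2-chloropyridin-4-yl)-2,3-dihydroxy-3-methylbutanedioate | COC(=O)[C@@](C)(O)[C@@](c1cc(Cl)ncc1Br)(O)C(=O)OC | intermediate
14 | dimethyl (2R,3S)-2-(5-bromo-2-chloropyridin-4-yl)-2-hydroxy-3-methyl-3-[(trimethylsilyl)oxy]butanedioate | COC(=O)[C@@](C)(O[Si](C)(C)C)[C@@](c1cc(Cl)ncc1Br)(O)C(=O)OC | intermediate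
15 | dimethyl (2R,3S)-2-(5-bromo-2-chloropyridin-4-yl)-3-methyl-2-[(triethylsilyl)oxy]-3-[(trimethylsilyl)oxy]butanedioate | COC(=O)[C@@](C)(O[Si](C)(C)C)[C@@](c1cc(Cl)ncc1Br)(O[Si](CC)(CC)CC)C(=O)OC | intermediate
16 | dimethyl (2R,3S)-2-[2-chloro-5-(chloromagnesio)pyridin-4-yl]-3-methyl-2-[(triethylsilyl)oxy]-3-[(trimethylsilyl)oxy]butanedioate (not isolated) | COC(=O)[C@@](C)(O[Si](C)(C)C)[C@@](c1cc(Cl)ncc1[Mg]Cl)(O[Si](CC)(CC)CC)C(=O)OC | intermediate
17 | methyl (5R,6S)-3-chloro-6-methyl-7-oxo-5-[(triethylsilyl)oxy]-6-[(trimethylsilyl)oxy]-6,7-dihydro-5H-cyclopenta[c]pyridine-5-carboxylate | Clc1cc2c(cn1)C(=O)[C@@](C)(O[Si](C)(C)C)[C@@]2(O[Si](CC)(CC)CC)C(=O)OC | intermediate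
18 | methyl (5R,6S)-3-chloro-6-hydroxy-6-methyl-7-oxo-5-[(triethylsilyl)oxy]-6,7-dihydro-5H-cyclopenta[c]pyridine-5-carboxylate (not isolated) | Clc1cc2c(cn1)C(=O)[C@@](C)(O)[C@@]2(O[Si](CC)(CC)CC)C(=O)OC | intermediate
19 | methyl (5R,6S)-6-acetoxy-3-chloro-6-methyl-7-oxo-5-[(triethylsilyl)oxy]-6,7-dihydro-5H-cyclopenta[c]pyridine-5-carboxylate | Clc1cc2c(cn1)C(=O)[C@@](C)(OC(C)=O)[C@@]2(O[Si](CC)(CC)CC)C(=O)OC | intermediate
20 | (S)-2-methylbutan-1-ol | CC[C@H](C)CO | starting material
21 | (S)-2-methylbutanal (not isolated) | CC[C@H](C)C=O | intermediate
22 | (2E,4S)-2,4-dimethylhex-2-enal | CC[C@H](C)/C=C(C)/C=O | intermediate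
23 | 2-[(1E,3E,5S)-3,5-dimethylhepta-1,3-dien-1-yl]-4,4,5,5-tetramethyl-1,3,2-dioxaborolane | CC[C@H](C)/C=C(C)/C=C/B1OC(C)(C)C(C)(C)O1 | intermediate
24 | methyl (5R,6S)-6-acetoxy-3-[(1E,3E,5S)-3,5-dimethylhepta-1,3-dien-1-yl]-6-methyl-7-oxo-5-[(triethylsilyl)oxy]-6,7-dihydro-5H-cyclopenta[c]pyridine-5-carboxylate | CC[C@H](C)/C=C(C)/C=C/c1cc2c(cn1)C(=O)[C@@](C)(OC(C)=O)[C@@]2(O[Si](CC)(CC)CC)C(=O)OC | intermediate
25 | methyl (5R,6S)-6-acetoxy-3-[(1E,3E,5S)-3,5-dimethylhepta-1,3-dien-1-yl]-5-hydroxy-6-methyl-7-oxo-6,7-dihydro-5H-cyclopenta[c]pyridine-5-carboxylate | CC[C@H](C)/C=C(C)/C=C/c1cc2c(cn1)C(=O)[C@@](C)(OC(C)=O)[C@@]2(O)C(=O)OC | target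

## Step count and least certain steps

Total: 14 steps. Longest linear sequence: 12 steps (steps 1–10, 13 and 14, from 1). The side chain takes 2 steps (11 and 12).

Step 6 (key step, proposed new method). The oxidant may fail to transfer oxygen to the hindered tetrasubstituted acceptor alkene while H2O2 is consumed by disproportionation. Facial discrimination may be poor because the two alkene ends differ only in aryl against methyl. Epoxidation may compete with dihydroxylation. Fallback with known chemistry: from 12, syn-dihydroxylation with ruthenium tetroxide made in situ (RuCl3 cat., NaIO4, EtOAc/MeCN/H2O, 0 °C), which is known to accept electron-poor and tetrasubstituted alkenes, should give racemic dimethyl (2RS,3SR)-2-(5-bromo-2-chloropyridin-4-yl)-2,3-dihydroxy-3-methylbutanedioate F1. Preparative chromatography on a chiral stationary phase then separates the enantiomers, and the route is rejoined at 13.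

Step 3. Proton transfer from 5 to the stabilised enolate and self-condensation of 5 may outrun the aldol addition, and the aldolate may revert before it is acetylated. Fallback: from 4, Riley oxidation (SeO2, dioxane, 90 °C) should give methyl 2-(5-bromo-2-chloropyridin-4-yl)-2-oxoacetate F2. Wittig olefination of its ketone with methyl 2-(triphenylphosphoranylidene)propanoate (toluene, 100 °C) then leads back to 8.

Step 7. Site selectivity between two tertiary hydroxyls may be incomplete with a group as small as trimethylsilyl, giving bis-silylation or the wrong mono-ether. Fallback, relying on selective removal instead of selective introduction: from 13, excess TESOTf/2,6-lutidine gives dimethyl (2R,3S)-2-(5-bromo-2-chloropyridin-4-yl)-3-methyl-2,3-bis[(triethylsilyl)oxy]butanedioate F3. PPTS in MeOH should cleave the less hindered ether on C3 to dimethyl (2R,3S)-2-(5-bromo-2-chloropyridin-4-yl)-3-hydroxy-3-methyl-2-[(triethylsilyl)oxy]butanedioate F4, and TMSCl/imidazole then gives 15.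

Step 9. Halogen–magnesium exchange next to a quaternary carbon may be slow at temperatures where the esters still resist the Grignard reagent, so intermolecular attack on an ester or reduction of the new ketone may compete. Loss of the O6 silyl group here would be harmless, since 18 is the next intermediate. Fallback with a different bond-forming principle: from 15, iBu2AlH (CH2Cl2, −78 °C) should reduce the less hindered ester on C3 to methyl (2R,3S)-2-(5-bromo-2-chloropyridin-4-yl)-3-methyl-4-oxo-2-[(triethylsilyl)oxy]-3-[(trimethylsilyl)oxy]butanoate F5. A Nozaki–Hiyama–Kishi ring closure (CrCl2, NiCl2 cat., DMF) gives methyl (5R,6R,7RS)-3-chloro-7-hydroxy-6-methyl-5-[(triethylsilyl)oxy]-6-[(trimethylsilyl)oxy]-6,7-dihydro-5H-cyclopenta[c]pyridine-5-carboxylate F6, and Dess–Martin periodinane oxidises it to 17.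

Step 13. The aqueous base may cleave the activated acetate, and protodeboronation of the dienyl boronate may outpace transmetalation. Fallback without base: from 22, a Takai-type olefination with Bu3SnCHBr2 and CrCl2 (LiI, THF/DMF) should give tributyl[(1E,3E,5S)-3,5-dimethylhepta-1,3-dien-1-yl]stannane F7. Stille coupling of F7 with 19 (Pd(PPh3)4, CuI, DMF, 60–80 °C) rejoins the route at 24.

## Further compounds

F1 | step 6 | racemic dimethyl (2RS,3SR)-2-(5-bromo-2-chloropyridin-4-yl)-2,3-dihydroxy-3-methylbutanedioate | COC(=O)[C@@](C)(O)[C@@](c1cc(Cl)ncc1Br)(O)C(=O)OC.COC(=O)[C@](C)(O)[C@](c1cc(Cl)ncc1Br)(O)C(=O)OC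
F2 | step 3 | methyl 2-(5-bromo-2-chloropyridin-4-yl)-2-oxoacetate | COC(=O)C(=O)c1cc(Cl)ncc1Br
F3 | step 7 | dimethyl (2R,3S)-2-(5-bromo-2-chloropyridin-4-yl)-3-methyl-2,3-bis[(triethylsilyl)oxy]butanedioate | COC(=O)[C@@](C)(O[Si](CC)(CC)CC)[C@@](c1cc(Cl)ncc1Br)(O[Si](CC)(CC)CC)C(=O)OC
F4 | step 7 | dimethyl (2R,3S)-2-(5-bromo-2-chloropyridin-4-yl)-3-hydroxy-3-methyl-2-[(triethylsilyl)oxy]butanedioate | COC(=O)[C@@](C)(O)[C@@](c1cc(Cl)ncc1Br)(O[Si](CC)(CC)CC)C(=O)OC
F5 | step 9 | methyl (2R,3S)-2-(5-bromo-2-chloropyridin-4-yl)-3-methyl-4-oxo-2-[(triethylsilyl)oxy]-3-[(trimethylsilyl)oxy]butanoate | O=C[C@@](C)(O[Si](C)(C)C)[C@@](c1cc(Cl)ncc1Br)(O[Si](CC)(CC)CC)C(=O)OC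
F6 | step 9 | methyl (5R,6R,7RS)-3-chloro-7-hydroxy-6-methyl-5-[(triethylsilyl)oxy]-6-[(trimethylsilyl)oxy]-6,7-dihydro-5H-cyclopenta[c]pyridine-5-carboxylate | Clc1cc2c(cn1)C(O)[C@@](C)(O[Si](C)(C)C)[C@@]2(O[Si](CC)(CC)CC)C(=O)OC
F7 | step 13 | tributyl[(1E,3E,5S)-3,5-dimethylhepta-1,3-dien-1-yl]stannane | CC[C@H](C)/C=C(C)/C=C/[Sn](CCCC)(CCCC)CCCC
A1 | alternative 1 | methyl (5R,6S)-6-acetoxy-3-[(1E,3E,5S)-3,5-dimethylhepta-1,3-dien-1-yl]-5-hydroxy-6-methyl-7-oxo-1-(trimethylsilyl)-6,7-dihydro-5H-cyclopenta[c]pyridine-5-carboxylate | CC[C@H](C)/C=C(C)/C=C/c1cc2c(c([Si](C)(C)C)n1)C(=O)[C@@](C)(OC(C)=O)[C@@]2(O)C(=O)OC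
A2 | alternative 1 | methyl (2R,3S)-3-acetoxy-2-ethynyl-2-hydroxy-3-methyl-4-oxo-6-(trimethylsilyl)hex-5-ynoate | C[Si](C)(C)C#CC(=O)[C@@](C)(OC(C)=O)[C@@](C#C)(O)C(=O)OC
A3 | alternative 1 | (2E,4E,6S)-4,6-dimethylocta-2,4-dienenitrile | CC[C@H](C)/C=C(C)/C=C/C#N
A4 | alternative 2 | methyl (5R,6S)-3-chloro-6-hydroxy-6-methyl-7-oxo-5-[(triethylsilyl)oxy]-6,7-dihydro-5H-cyclopenta[c]pyridine-5-carboxylate (identical with 18) | Clc1cc2c(cn1)C(=O)[C@@](C)(O)[C@@]2(O[Si](CC)(CC)CC)C(=O)OC
A5 | alternative 2 | methyl (2R)-2-(2-chloro-5-formylpyridin-4-yl)-3-oxo-2-[(triethylsilyl)oxy]butanoate | CC(=O)[C@@](c1cc(Cl)ncc1C=O)(O[Si](CC)(CC)CC)C(=O)OC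
A6 | alternative 3 | methyl (5R,6S)-6-acetoxy-3-chloro-5-hydroxy-6-methyl-7-oxo-6,7-dihydro-5H-cyclopenta[c]pyridine-5-carboxylate | Clc1cc2c(cn1)C(=O)[C@@](C)(OC(C)=O)[C@@]2(O)C(=O)OC
A7 | alternative 3 | methyl (3R)-3-acetoxy-4-[6-chloro-4-(4,4,5,5-tetramethyl-1,3,2-dioxaborolan-2-yl)pyridin-3-yl]-3-methyl-2,4-dioxobutanoate | COC(=O)C(=O)[C@](C)(OC(C)=O)C(=O)c1cnc(Cl)cc1B1OC(C)(C)C(C)(C)O1
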